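# The target by twofold allylboration of a central bis(allylboronate)

**Compound numbers used throughout:** 1 diethyl adipate; 2 acetaldehyde; 3 dilithium bis-enolate; 4 bis-aldol; 5 bis(β-keto ester); 6 disodium bis-enolate; 7 bis(Z-enol triflate); 8 5-bromo-2-methylpent-2-ene; 9 its Grignard reagent; 10 bis-enoate; 11 bis(allylic alcohol); 12 bis(pinacolato)diboron; 13 bis(allylboronate); 14 4-methylpent-4-en-1-ol; 15 4-methylpent-4-enal; 16 bis(borate) adduct; 17 hexaene diol; 18 bis-epoxide; 19 bis-oxepane; 20 C2-symmetric diol; 21 target.

## Analysis of the target

The target (21) consists of two trans-fused oxepane–cyclohexene bicycles joined through their alkene carbons C11 and C14 by the C12–C13 ethano bridge (squalene-type numbering, in which C2 and C23 are the gem-dimethyl ether carbons, C3 is the ketone carbon and C22 the carbinol carbon). Apart from the oxidation level at C3 versus C22 the molecule is C2-symmetric. There are five stereocentres: the methyl-bearing quaternary carbons C6 and C19 (both S), the adjacent ether methines C7 and C18 (both S), and the remote carbinol C22 (R); at each ring fusion the angular methyl and the methine hydrogen are anti. The only C=C bonds are the tetrasubstituted ring alkenes C10=C11 and C14=C15, each next to a quaternary carbon, and they are sensitive to acid-induced migration and to electrophilic oxidants. The α-alkoxy ketone is enolisable at C4 but has no epimerisable neighbour. The hard points are the quaternary/oxygenated pair C6/C7 (twice, with absolute control), the hindered tetrasubstituted alkenes, a seven-membered ether closed onto a fully substituted carbon, and the late differentiation of C3 from C22. The strategy rests on the array O–C7–C6(CH3)(C5)–C11(=C)–C12, a homoallylic alcohol with an all-carbon quaternary centre between carbinol and alkene. This is the retron of a γ,γ-disubstituted allylboronate adding to an aldehyde, and because C11 and C14 are separated by only two methylenes, both arrays can be drawn from one central bis(allyl) reagent.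

## Retrosynthetic reasoning

**21 ⇒ 20.** The target differs from the C2-symmetric diol 20 only in the oxidation level of one carbinol, so the last operation is oxidation of one of two equivalent secondary alcohols. Cutting here lets every earlier bond be made twice in one flask. The price is a statistical last step, accepted because 20 is recoverable.

**20 ⇒ 19.** Both ring alkenes (C10=C11, C14=C15) are cut. This is the only opening of the carbocycles that leaves the C6/C7 pairs untouched. It turns each cyclohexene into two arms ending in 1,1-disubstituted alkenes: a methylidene on C11 (C14) and a methallyl terminus at C10 (C15). The forward step is a twofold ring-closing metathesis to tetrasubstituted cyclohexenes. The C11 methylidene it needs is exactly what an allyl transposition leaves behind.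

**19 ⇒ 18.** The C2–O and C23–O ether bonds are cut, revealing the C7/C18 hydroxyls and trisubstituted epoxides at C2–C3 and C22–C23. The ether is cut at the fully substituted carbon because C2 carries no stereochemistry, C7 acts only as a spectator nucleophile, and C3 keeps its C–O bond. The forward reaction must steer the hydroxyl to the tertiary epoxide carbon (seven-membered endo mode) and away from C3.

**18 ⇒ 17.** The epoxides come from the two trisubstituted side-chain alkenes of 17 by reagent-controlled oxygen transfer, which sets C3 and C22 far from all other stereocentres. The oxidant must prefer the trisubstituted alkenes over four 1,1-disubstituted ones. Epoxidation and ether closure are placed before metathesis because a prenyl-type alkene left in the metathesis substrate would close a cyclopentene onto the C11 methylidene.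

**17 ⇒ 13 + 15 (key disconnection).** The C6–C7 and C18–C19 bonds are cut. Each is the bond between the γ-carbon of an allylboron unit and an aldehyde carbon, so 17 falls apart into the bis(allylboronate) 13 and two molecules of aldehyde 15. This gives up four stereocentres, two skeletal bonds and 12 of the 30 target carbons in one operation, from achiral acyclic pieces. The forward reaction must relay the alkene geometry of 13 into the C6/C7 relationship through a closed transition state and obtain the absolute sense from a chiral acid acting identically at both ends.

**13 ⇒ 11 + 12.** The two C–B bonds are traced to allylic C–O bonds. The borylation must place boron on the CH2 terminus and keep the geometry of the fully substituted alkene.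

**11 ⇒ 10 ⇒ 7 + 8.** The allylic alcohols come from the esters of 10. The C5–C6 and C19–C20 bonds are then cut at the alkene, which becomes a cross-coupling of Grignard reagent 9 (from 8) with the enol triflate 7. The point of cutting here is that the alkene geometry is reduced to the geometry of a chelated β-keto ester enolate.

**7 ⇒ 5 ⇒ 4 ⇒ 1 + 2.** The enol triflate comes from bis(β-keto ester) 5. Direct C-acylation of 1 risks Dieckmann closure and O-acylation, so 5 is reached by double aldol addition of the bis-enolate 3 to two molecules of 2 and oxidation of 4.

**15 ⇒ 14.** The volatile aldehyde is made fresh by oxidation of the commercial alcohol.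

## Alternatives that were turned down

**Alternative 1: oxepanones by one-carbon expansion of pyranones.**
- Disconnection: C3–C4/C4–C5 and C20–C21/C21–C22, so each oxepanone is traced to a six-membered 2,2-dimethylpyran-3-one lacking C4 (C21), the bis(pyranone) A2.
- Forward key step: Lewis-acid-promoted insertion of a silyl diazomethane carbon into both ketones of A2, with migration of the ring methylene next to the quaternary carbon (Tiffeneau–Demjanov type), to give the bis(oxepan-3-one) A1. One stereoselective reduction of A1 would then give 21.
- For it: six-membered ethers form more dependably than oxepanes, so the seven-membered closure is avoided altogether. On that point this route is stronger than the chosen one. A1 is already at the ketone level, so the endgame is a mono-reduction (statistically no worse than a mono-oxidation).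
- Against it: each ketone has two α-carbons, the C5 methylene and the oxygen-bearing quaternary C2. Exclusive migration of C5 is needed at both sites and any error is multiplied. The Lewis acid must also spare two tetrasubstituted alkenes. The step adds two carbons but creates no stereocentre and solves neither the C6/C7 pairs nor the ring alkenes, all of which A2 must already contain. C22 would rest on substrate-controlled hydride delivery.
- Comparison: the chosen key step makes two skeletal bonds and four stereocentres and brings in all remaining carbons. In exchange for accepting the endo epoxide opening, it sets C22 by reagent control before any ring exists.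

**Alternative 2: diyne plus two enones by asymmetric conjugate alkenylation.**
- Disconnection: C6–C11 and C14–C19, the bonds from each quaternary carbon to the central diene.
- Forward key step: internal hydroalumination of diyne A4 to a bis(2-alkenyl)alane, which adds 1,4 to two molecules of enone A5 under a chiral N-heterocyclic-carbene copper catalyst (generated from CuCl2·2H2O) to give diketone A3 with both quaternary stereocentres.
- For it: it is the shortest access to the C11–C14 diene with both quaternary centres, from two commercial pieces. Conjugate alkenylation of β-methyl enones is probably more dependable in enantiocontrol than allylboration with a fully substituted boronate. For the quaternary centres alone it is the stronger plan.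
- Against it: A3 holds only 20 of the 30 carbons and none of the oxygen-bearing stereocentres. Its six-membered rings are not the cyclohexenes of 21, since C11 is exocyclic. In the most economical mapping the ring carbons become C7, C2, C3, C4 and C5 of the oxepane after oxygen insertion (a Baeyer–Villiger step choosing between two similar methylenes). C7 would then be an O–CH2 group that still needs its C8 substituent and its configuration next to the quaternary carbon. The gem-dimethyl groups, the C3 oxygen and the whole C8–C10 arm are also missing.
- Comparison: the chosen step forms C6 and C7 together, with the C7 oxygen and the C8–C10 arm already in place and the C11 methylidene positioned for ring closure. Far less remains to be done after it.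

**Alternative 3: oxepane first, cyclohexenes closed onto the lactone carbonyls.**
- Disconnection: C7=C8 and C17=C18 of the bis(enol ether) A6, which is traced to the bis(lactone) A7 carrying terminal alkenes on acyclic, tetrasubstituted C10=C11 (C14=C15) arms.
- Forward key step: a titanium alkylidene of the Takai–Utimoto type (from TiCl4, TMEDA, Zn, catalytic PbCl2 and CH3CHBr2) exchanges with each terminal alkene and then olefinates the lactone carbonyl, closing both carbocycles as cyclic enol ethers (A6). Reduction of the enol ethers, desilylation and mono-oxidation would follow.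
- For it: the seven-membered ring is secured early by lactonisation, which is more reliable than an endo epoxide opening. The ring-closing event makes a trisubstituted enol ether, which is easier than a tetrasubstituted alkene by metathesis. On both points it is stronger than the chosen route.
- Against it: a stoichiometric low-valent titanium reagent must act twice on neopentylic lactone carbonyls next to C6. C6 has to be installed beforehand as an α-quaternary lactone stereocentre by separate asymmetric chemistry. The tetrasubstituted alkenes must be carried acyclic with defined geometry. C7 and C18 are set only at the end, by face-selective reduction of enol ethers that sit in skipped cyclohexadienes.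
- Comparison: the chosen strategy sets C6 and C7 in one catalyst-controlled step from achiral material and defers only the ring closures. It offers stereochemical economy and convergence in place of the safer ether formation.

Key step: step 8

**Remarks on the chemistry (assumptions):**
- The (R) antipode of the phosphoric acid is assumed to direct the allyl group to the Re face of the aldehyde, as it does with simple allyl- and crotylboronates; if the sense were opposite, the (S) acid would be used.
- The D-fructose-derived Shi ketone is assumed to give the (R)-epoxide from R–CH=C(CH3)2 alkenes, as the spiro transition-state model predicts.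
- Steps 1, 4, 6 and 8 are twofold reactions in which two molecules of one numbered compound each leave atoms in the product; the first molecule stands on the Reactants line and the second under the reagents that add atoms.

## Route

**Step 1**
Reactants: 1 diethyl adipate; 2 acetaldehyde
Product: 4 diethyl 2,5-bis(1-hydroxyethyl)hexanedioate (mixture of diastereomers), via dilithium bis-enolate 3 (not isolated)
Conditions: LiN(i-Pr)2 (2.3 equiv), THF, −78 °C, inverse addition of 1; 2 (3 equiv), −78 °C; AcOH quench at −78 °C
Reagents that add atoms: acetaldehyde (second molecule of 2), CC=O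
Why: Lithium ester-enolate aldol addition at both α-carbons, one molecule of 2 being taken up at each; the doubly deprotonated diester has no neutral ester left for Dieckmann closure, and addition to the aldehyde at −78 °C outruns any Claisen pathway. The stereocentres formed are erased in steps 2 and 3.

**Step 2**
Reactants: 4 diethyl 2,5-bis(1-hydroxyethyl)hexanedioate
Product: 5 diethyl 2,5-diacetylhexanedioate (mixture of diastereomers)
Conditions: Dess–Martin periodinane (2.6 equiv), CH2Cl2, 0 °C → rt
Reagents that add atoms: none
Why: Dess–Martin oxidation of β-hydroxy esters to β-keto esters under non-basic conditions that avoid retro-aldol cleavage.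

**Step 3**
Reactants: 5 diethyl 2,5-diacetylhexanedioate
Product: 7 diethyl (2Z,5Z)-2,5-bis[1-(trifluoromethanesulfonyloxy)ethylidene]hexanedioate, via disodium bis-enolate 6 (not isolated)
Conditions: NaH (2.4 equiv), Et2O, 0 °C; Tf2O (2.4 equiv), −78 → 0 °C
Reagents that add atoms: trifluoromethanesulfonic anhydride, O=S(=O)(OS(=O)(=O)C(F)(F)F)C(F)(F)F
Why: O-Triflation of a β-keto ester enolate; in the weakly coordinating solvent sodium is chelated between the enolate and ester oxygens, so the triflate should form cis to the ester (Z) at both ends. This geometry later becomes the C6 and C19 configuration.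

**Step 4**
Reactants: 7 diethyl (2Z,5Z)-2,5-bis[1-(trifluoromethanesulfonyloxy)ethylidene]hexanedioate; 8 5-bromo-2-methylpent-2-ene
Product: 10 diethyl (2Z,5Z)-2,5-bis(6-methylhept-5-en-2-ylidene)hexanedioate, via (4-methylpent-3-en-1-yl)magnesium bromide 9 (not isolated)
Conditions: 8 (2.8 equiv), Mg turnings, THF, 35 °C; then 7, Fe(acac)3 (10 mol%), THF/NMP, −30 °C
Reagents that add atoms: 5-bromo-2-methylpent-2-ene (second molecule of 8 likewise converted into 9), CC(C)=CCCBr
Why: Iron-catalysed Kumada-type cross-coupling of alkenyl triflates with an alkyl Grignard reagent; it is fast at −30 °C, so the esters are not attacked. It proceeds with retention, so the C5 chain enters cis to the ester and the methyl stays trans.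

**Step 5**
Reactants: 10 diethyl (2Z,5Z)-2,5-bis(6-methylhept-5-en-2-ylidene)hexanedioate
Product: 11 (2Z,5Z)-2,5-bis(6-methylhept-5-en-2-ylidene)hexane-1,6-diol
Conditions: i-Bu2AlH (4.8 equiv), CH2Cl2, −78 → 0 °C; aq. potassium sodium tartrate work-up
Reagents that add atoms: none
Why: 1,2-Reduction of α,β-unsaturated esters to allylic alcohols; the fully substituted alkene blocks conjugate reduction and its geometry is untouched.

**Step 6**
Reactants: 11 (2Z,5Z)-2,5-bis(6-methylhept-5-en-2-ylidene)hexane-1,6-diol; 12 bis(pinacolato)diboron
Product: 13 (6E,10E)-2,6,11,15-tetramethyl-7,10-bis[(4,4,5,5-tetramethyl-1,3,2-dioxaborolan-2-yl)methyl]hexadeca-2,6,10,14-tetraene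
Conditions: 12 (2.6 equiv), [Pd(MeCN)4](BF4)2 (5 mol%), DMSO/MeOH (1:1), 40 °C
Reagents that add atoms: bis(pinacolato)diboron (second molecule of 12), CC1(C)OB(OC1(C)C)B1OC(C)(C)C(C)(C)O1
Why: Palladium-catalysed borylation of allylic alcohols (Miyaura-type allylic borylation through an η3-allylpalladium intermediate); boron should go to the unsubstituted CH2 terminus. The geometry of the fully substituted terminus should be kept, because syn/anti exchange would have to pass through a tertiary σ-allyl species.

**Step 7**
Reactants: 14 4-methylpent-4-en-1-ol
Product: 15 4-methylpent-4-enal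
Conditions: TEMPO (10 mol%), PhI(OAc)2 (1.1 equiv), CH2Cl2, rt; used as a solution after short-path distillation
Reagents that add atoms: none
Why: Nitroxyl-catalysed oxidation of a primary alcohol to the aldehyde without over-oxidation or alkene migration.

**Step 8**
Reactants: 13 (6E,10E)-bis(allylboronate); 15 4-methylpent-4-enal
Product: 17 (5S,6S,11S,12S)-2,6,11,15-tetramethyl-7,10-dimethylidene-6,11-bis(4-methylpent-3-en-1-yl)hexadeca-1,15-diene-5,12-diol, via bis(pinacol borate) adduct 16 (not isolated)
Conditions: 15 (3 equiv), (R)-TRIP [(R)-3,3'-bis(2,4,6-triisopropylphenyl)-1,1'-binaphthyl-2,2'-diyl hydrogen phosphate] (10 mol%), 4 Å molecular sieves, toluene, −30 → 0 °C; then aq. NaHCO3, rt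
Reagents that add atoms: 4-methylpent-4-enal (second molecule of 15), CC(=C)CCC=O
Why: Each allyl–B(pin) unit should add to one molecule of the aldehyde through its γ-carbon (C6 or C19) in a closed six-membered chair in which boron binds the carbonyl oxygen, the phosphoric acid hydrogen-bonds to a boronate oxygen and the aldehyde chain sits equatorial; this is the chiral-phosphoric-acid-catalysed allylboration of aldehydes with γ,γ-disubstituted allylboronates, run twice on one reagent. No ring closes; the C6–C7 and C18–C19 bonds form and the allyl shift leaves the C11 and C14 methylidene groups. The relative configuration of each C6/C7 pair follows from the (E)-geometry of 13: the methyl trans to CH2B ends anti, and the C5 chain cis to CH2B ends syn, to the new hydroxyl in the extended C8–C7–C6–C11 chain, which is the relationship of the trans ring fusion. The absolute configuration comes from the catalyst, which should shield the Si face of the aldehyde so that C6 attacks the Re face, giving 7S and hence 6S; the same sense operates at the remote second terminus. γ-Selectivity is inherent in the cyclic transition state, and the alkenes of 15 and of the side chains are spectators. Because two independent catalyst-controlled events are combined, the minor sense should end mostly in the separable meso-type (6S,7S,18R,19R) diastereomer, so the C2-symmetric diol is expected in higher enantiopurity than a single addition would give. The step needs a geometrically pure boronate and enough catalyst turnover to outrun the uncatalysed background; low temperature and sieves serve both.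

**Step 9**
Reactants: 17 (5S,6S,11S,12S)-hexaene diol
Product: 18 (5S,6S,11S,12S)-6,11-bis{2-[(2R)-3,3-dimethyloxiran-2-yl]ethyl}-2,6,11,15-tetramethyl-7,10-dimethylidenehexadeca-1,15-diene-5,12-diol
Conditions: D-fructose-derived Shi ketone (0.6 equiv), Oxone (2KHSO5·KHSO4·K2SO4; 2.6 equiv KHSO5), K2CO3, Bu4NHSO4 (cat.), MeCN/CH2(OMe)2/aq. Na2B4O7–Na2EDTA buffer (pH 10.5), 0 °C; stopped after two oxygen transfers
Reagents that add atoms: potassium peroxymonosulfate (active component of Oxone), [K+].[O-]S(=O)(=O)OO
Why: Shi asymmetric epoxidation; the chiral dioxirane should transfer oxygen fastest to the electron-rich trisubstituted side-chain alkenes, the 1,1-disubstituted alkenes being poorer and (at C11/C14) hindered substrates. The spiro transition state should give the (R)-epoxide at C3 and C22 independently of the remote C6/C7 centres, and the basic buffer keeps the hydroxy epoxide from cyclising.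

**Step 10**
Reactants: 18 bis-epoxide
Product: 19 (3R,6S,7S,3'R,6'S,7'S)-6,6'-(hexa-1,5-diene-2,5-diyl)bis[2,2,6-trimethyl-7-(3-methylbut-3-en-1-yl)oxepan-3-ol]
Conditions: BF3·OEt2 (0.4 equiv), CH2Cl2, −78 → −40 °C; Et3N quench
Reagents that add atoms: none
Why: Lewis-acid-promoted intramolecular opening of a trisubstituted epoxide by a hydroxyl (hydroxy-epoxide cyclisation); coordination of BF3 lengthens the C–O bond at the gem-dimethyl carbon C2 (C23), and O7 (O18) should be captured there in the seven-membered endo mode. C3 and C22 keep their C–O bonds and (R) configuration, and no new stereocentre arises.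

**Step 11**
Reactants: 19 bis-oxepane tetraene
Product: 20 6,6'-(ethane-1,2-diyl)bis[(3R,5aS,9aS)-2,2,5a,7-tetramethyl-2,3,4,5,5a,8,9,9a-octahydro-1-benzoxepin-3-ol]
Conditions: second-generation Grubbs catalyst RuCl2(H2IMes)(PCy3)(=CHPh) (2 × 10 mol%), toluene (5 mM), 80 °C, argon sparge
Reagents that add atoms: none
Why: Twofold ring-closing metathesis of 1,1-disubstituted alkene pairs to tetrasubstituted cyclohexenes; the six-ring closure is the only low-strain pairing (C11 with C14 would give a cyclobutene), and loss of ethene drives it. Hydroxyls and ethers are tolerated, and the trans ring fusion is already fixed by C6 and C7.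

**Step 12**
Reactants: 20 C2-symmetric diol
Product: 21 target
Conditions: Dess–Martin periodinane (1.0 equiv), NaHCO3, CH2Cl2, 0 °C; recovered 20 recycled
Reagents that add atoms: none
Why: Dess–Martin oxidation of one of two equivalent secondary carbinols; with one equivalent a statistical mixture is expected, from which the hydroxy ketone is separated. C2 is quaternary, so nothing next to the new ketone can epimerise.

## Compound list

1 | diethyl adipate (diethyl hexanedioate) | CCOC(=O)CCCCC(=O)OCC | starting material
2 | acetaldehyde | CC=O | starting material
3 | dilithium bis-enolate of diethyl adipate (formed in situ) | [Li+].[Li+].CCOC([O-])=CCCC=C([O-])OCC | intermediate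
4 | diethyl 2,5-bis(1-hydroxyethyl)hexanedioate (mixture of diastereomers) | CCOC(=O)C(CCC(C(C)O)C(=O)OCC)C(C)O | intermediate
5 | diethyl 2,5-diacetylhexanedioate (mixture of diastereomers) | CCOC(=O)C(CCC(C(C)=O)C(=O)OCC)C(C)=O | intermediate
6 | disodium bis-enolate of 5 (chelated, formed in situ) | [Na+].[Na+].CCOC(=O)C(CCC(C(=O)OCC)=C(C)[O-])=C(C)[O-] | intermediate
7 | diethyl (2Z,5Z)-2,5-bis[1-(trifluoromethanesulfonyloxy)ethylidene]hexanedioate (triflate cis to ester at both alkenes) | CCOC(=O)/C(CC/C(C(=O)OCC)=C(\C)OS(=O)(=O)C(F)(F)F)=C(/C)OS(=O)(=O)C(F)(F)F | intermediate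
8 | 5-bromo-2-methylpent-2-ene | CC(C)=CCCBr | starting material
9 | (4-methylpent-3-en-1-yl)magnesium bromide (formed in situ) | CC(C)=CCC[Mg]Br | intermediate
10 | diethyl (2Z,5Z)-2,5-bis(6-methylhept-5-en-2-ylidene)hexanedioate (C5 chain cis to ester) | CCOC(=O)/C(CC/C(C(=O)OCC)=C(\C)CCC=C(C)C)=C(/C)CCC=C(C)C | intermediate
11 | (2Z,5Z)-2,5-bis(6-methylhept-5-en-2-ylidene)hexane-1,6-diol | OC/C(CC/C(CO)=C(\C)CCC=C(C)C)=C(/C)CCC=C(C)C | intermediate
12 | bis(pinacolato)diboron | CC1(C)OB(OC1(C)C)B1OC(C)(C)C(C)(C)O1 | starting material
13 | (6E,10E)-2,6,11,15-tetramethyl-7,10-bis[(4,4,5,5-tetramethyl-1,3,2-dioxaborolan-2-yl)methyl]hexadeca-2,6,10,14-tetraene | CC1(C)OB(C/C(=C(/C)CCC=C(C)C)CC/C(CB2OC(C)(C)C(C)(C)O2)=C(\C)CCC=C(C)C)OC1(C)C | intermediate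
14 | 4-methylpent-4-en-1-ol | CC(=C)CCCO | starting material
15 | 4-methylpent-4-enal | CC(=C)CCC=O | intermediate
16 | bis(pinacol borate) of 17 (formed in situ) | C=C(CCC(=C)[C@](C)(CCC=C(C)C)[C@@H](OB1OC(C)(C)C(C)(C)O1)CCC(C)=C)[C@](C)(CCC=C(C)C)[C@@H](OB1OC(C)(C)C(C)(C)O1)CCC(C)=C | intermediate
17 | (5S,6S,11S,12S)-2,6,11,15-tetramethyl-7,10-dimethylidene-6,11-bis(4-methylpent-3-en-1-yl)hexadeca-1,15-diene-5,12-diol | C=C(CCC(=C)[C@](C)(CCC=C(C)C)[C@@H](O)CCC(C)=C)[C@](C)(CCC=C(C)C)[C@@H](O)CCC(C)=C | intermediate
18 | (5S,6S,11S,12S)-6,11-bis{2-[(2R)-3,3-dimethyloxiran-2-yl]ethyl}-2,6,11,15-tetramethyl-7,10-dimethylidenehexadeca-1,15-diene-5,12-diol | C=C(CCC(=C)[C@](C)(CC[C@H]1OC1(C)C)[C@@H](O)CCC(C)=C)[C@](C)(CC[C@H]1OC1(C)C)[C@@H](O)CCC(C)=C | intermediate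
19 | (3R,6S,7S,3'R,6'S,7'S)-6,6'-(hexa-1,5-diene-2,5-diyl)bis[2,2,6-trimethyl-7-(3-methylbut-3-en-1-yl)oxepan-3-ol] | C=C(CCC(=C)[C@]1(C)CC[C@@H](O)C(C)(C)O[C@H]1CCC(C)=C)[C@]1(C)CC[C@@H](O)C(C)(C)O[C@H]1CCC(C)=C | intermediate
20 | 6,6'-(ethane-1,2-diyl)bis[(3R,5aS,9aS)-2,2,5a,7-tetramethyl-2,3,4,5,5a,8,9,9a-octahydro-1-benzoxepin-3-ol] | C(CC1=C(C)CC[C@@H]2OC(C)(C)[C@H](O)CC[C@@]12C)C1=C(C)CC[C@@H]2OC(C)(C)[C@H](O)CC[C@@]12C | intermediate
21 | (5aS,9aS)-6-{2-[(3R,5aS,9aS)-3-hydroxy-2,2,5a,7-tetramethyl-2,3,4,5,5a,8,9,9a-octahydro-1-benzoxepin-6-yl]ethyl}-2,2,5a,7-tetramethyl-4,5,5a,8,9,9a-hexahydro-1-benzoxepin-3(2H)-one | CC1=C(CCC2=C(C)CC[C@@H]3OC(C)(C)[C@H](O)CC[C@@]23C)[C@]2(C)CCC(=O)C(C)(C)O[C@H]2CC1 | target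

## Step count and least certain steps

Total step count: 12 (step 7 is a one-step branch). Longest linear sequence: 11 steps (steps 1–6 and 8–12).

**Step 8 (key step).** The most likely failure is insufficient turnover of the doubly hindered (β-branched, γ,γ-disubstituted) allylboron units under acid catalysis at the low temperature needed for selectivity. An uncatalysed, unselective pathway or an incomplete second addition would then erode enantio- and diastereocontrol. The fallback keeps the allylboration but moves the source of asymmetry from the catalyst to the boron ligand (Roush-type tartrate allylboronate). It sets out from 11: palladium-catalysed borylation with B2(OH)4 ([Pd(MeCN)4](BF4)2 cat., DMSO/MeOH) should give the [(6E,10E)-tetraene-7,10-diyl]bis(methylene)diboronic acid F1. This is esterified directly with D-(−)-diisopropyl tartrate (the (S,S) ester, whose allylboronates are expected to add to the aldehyde Re face) over MgSO4 to the bis(tartrate allylboronate) F2. F2 is more electrophilic at boron than 13 and should add to 15 without catalyst in toluene at −78 °C through the same chair; hydrolysis returns the route to 17.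

**Step 9.** The risk is loss of chemoselectivity: oxygen transfer to the two methallyl-type alkenes before both trisubstituted alkenes have reacted, or stalling at the mono-epoxide. The fallback moves the epoxidation to a stage where no electron-rich competitor exists. It sets out from 10, whose only other C=C bonds are electron-poor, fully substituted enoates. Shi epoxidation under the step 9 conditions should give the bis-epoxy diester F3. Reduction with i-Bu2AlH at −78 °C gives the bis-epoxy diol F4. Acetylation (Ac2O, pyridine) gives the diacetate F5. Neutral Miyaura borylation (12, Pd(dba)2, DMSO, 50 °C) gives the bis-epoxy bis(allylboronate) F6. F6 is then taken through the allylboration of step 8 with 15, and work-up returns the route to 18. The epoxides have to survive the phosphoric acid at low temperature, which is the price of this detour.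

**Step 10.** The risk is closure through the secondary epoxide carbon C3 (six-membered exo mode), or a hydride shift to the isopropyl ketone, at the expense of the seven-membered endo ether. The fallback forms the same C2–O bond by Markovnikov addition to an alkene, at a stage where no other alkene can compete. It sets out from 18: ring-closing metathesis under the step 11 conditions (the epoxides are spectators) should give the bis(cyclohexenol) bis-epoxide F7. Base-induced epoxide-to-allylic-alcohol isomerisation with diethylaluminium 2,2,6,6-tetramethylpiperidide (toluene, 0 °C) gives the bis(isopropenyl carbinol) F8, with C3 and C22 untouched. Intramolecular alkoxymercuration–demercuration (Hg(OCOCF3)2, CH2Cl2, 0 °C; then NaBH4, aq. NaOH) adds O7/O18 to the tertiary alkene carbon and returns the route to 20.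

**Step 11.** The risk is that the ruthenium alkylidene derived from the second-generation Grubbs catalyst does not engage the hindered C11/C14 methylidene next to the quaternary carbon. This would leave mono-cyclised material, dimerisation through the methallyl termini, or alkene migration at the high temperature required. The fallback replaces alkene metathesis by reductive carbonyl coupling. It sets out from 19: ozonolysis of all four 1,1-disubstituted alkenes (O3, CH2Cl2/MeOH, −78 °C; Me2S) gives the tetraketone F9, 1,4-bis[(3R,6R,7S)-3-hydroxy-2,2,6-trimethyl-7-(3-oxobutyl)oxepan-6-yl]butane-1,4-dione. Twofold intramolecular McMurry coupling of the two 1,6-diketone pairs (TiCl3(DME)1.5, Zn–Cu couple, DME, reflux, high dilution, excess reagent to absorb the free hydroxyls) forms both tetrasubstituted ring alkenes and returns the route to 20.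

**Step 12.** The two carbinols react independently, so over-oxidation to the diketone alongside unreacted diol is expected and limits the yield per pass. The fallback turns the desymmetrisation into a reduction. It sets out from 20: exhaustive Dess–Martin oxidation gives the C2-symmetric diketone F10. Reduction of one ketone under catalyst control ((S)-2-methyl-CBS-oxazaborolidine, BH3·SMe2 limited to about half the hydride needed for both ketones, THF, −30 °C) should deliver the (22R)-carbinol, the C(CH3)2–O group acting as the large substituent, and returns the route to 21. This is still statistical, but it recycles all over-oxidised material and resets C22 by reagent control.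

## Further compounds

F1 | step 8 | {[(6E,10E)-2,6,11,15-tetramethylhexadeca-2,6,10,14-tetraene-7,10-diyl]bis(methylene)}diboronic acid | OB(O)C/C(=C(/C)CCC=C(C)C)CC/C(CB(O)O)=C(\C)CCC=C(C)C
F2 | step 8 | tetraisopropyl (4S,5S,4'S,5'S)-2,2'-{[(6E,10E)-2,6,11,15-tetramethylhexadeca-2,6,10,14-tetraene-7,10-diyl]bis(methylene)}bis(1,3,2-dioxaborolane-4,5-dicarboxylate) | CC(C)OC(=O)[C@H]1OB(C/C(=C(/C)CCC=C(C)C)CC/C(CB2O[C@H](C(=O)OC(C)C)[C@@H](C(=O)OC(C)C)O2)=C(\C)CCC=C(C)C)O[C@@H]1C(=O)OC(C)C
F3 | step 9 | diethyl (2Z,5Z)-2,5-bis{4-[(2R)-3,3-dimethyloxiran-2-yl]butan-2-ylidene}hexanedioate | CCOC(=O)/C(CC/C(C(=O)OCC)=C(\C)CC[C@H]1OC1(C)C)=C(/C)CC[C@H]1OC1(C)C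
F4 | step 9 | (2Z,5Z)-2,5-bis{4-[(2R)-3,3-dimethyloxiran-2-yl]butan-2-ylidene}hexane-1,6-diol | OC/C(CC/C(CO)=C(\C)CC[C@H]1OC1(C)C)=C(/C)CC[C@H]1OC1(C)C
F5 | step 9 | (2Z,5Z)-2,5-bis{4-[(2R)-3,3-dimethyloxiran-2-yl]butan-2-ylidene}hexane-1,6-diyl diacetate | CC(=O)OC/C(CC/C(COC(C)=O)=C(\C)CC[C@H]1OC1(C)C)=C(/C)CC[C@H]1OC1(C)C
F6 | step 9 | bis-epoxy bis(allylboronate), the (E,E)-bis[(pinacolboryl)methyl] analogue of 13 with (R)-3,3-dimethyloxiranyl side-chain termini | CC1(C)OB(C/C(=C(/C)CC[C@H]3OC3(C)C)CC/C(CB2OC(C)(C)C(C)(C)O2)=C(\C)CC[C@H]3OC3(C)C)OC1(C)C
F7 | step 10 | 3,3'-(ethane-1,2-diyl)bis{(1S,2S)-2-{2-[(2R)-3,3-dimethyloxiran-2-yl]ethyl}-2,4-dimethylcyclohex-3-en-1-ol} | C(CC1=C(C)CC[C@H](O)[C@@]1(C)CC[C@H]2OC2(C)C)C1=C(C)CC[C@H](O)[C@@]1(C)CC[C@H]2OC2(C)C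
F8 | step 10 | 3,3'-(ethane-1,2-diyl)bis{(1S,2S)-2-[(3R)-3-hydroxy-4-methylpent-4-en-1-yl]-2,4-dimethylcyclohex-3-en-1-ol} | C(CC1=C(C)CC[C@H](O)[C@@]1(C)CC[C@@H](O)C(C)=C)C1=C(C)CC[C@H](O)[C@@]1(C)CC[C@@H](O)C(C)=C
F9 | step 11 | 1,4-bis[(3R,6R,7S)-3-hydroxy-2,2,6-trimethyl-7-(3-oxobutyl)oxepan-6-yl]butane-1,4-dione | O=C(CCC(=O)[C@]1(C)CC[C@@H](O)C(C)(C)O[C@H]1CCC(C)=O)[C@]1(C)CC[C@@H](O)C(C)(C)O[C@H]1CCC(C)=O
F10 | step 12 | 6,6'-(ethane-1,2-diyl)bis[(5aS,9aS)-2,2,5a,7-tetramethyl-4,5,5a,8,9,9a-hexahydro-1-benzoxepin-3(2H)-one] | C(CC1=C(C)CC[C@@H]2OC(C)(C)C(=O)CC[C@@]12C)C1=C(C)CC[C@@H]2OC(C)(C)C(=O)CC[C@@]12C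
A1 | alternative 1 | C2-symmetric bis(oxepan-3-one), the 3,22-dioxo analogue of the target | C(CC1=C(C)CC[C@@H]2OC(C)(C)C(=O)CC[C@@]12C)C1=C(C)CC[C@@H]2OC(C)(C)C(=O)CC[C@@]12C
A2 | alternative 1 | C2-symmetric bis(pyran-3-one), 5,5'-(ethane-1,2-diyl)bis[2,2,4a,6-tetramethyl-4a,7,8,8a-tetrahydro-2H-chromen-3(4H)-one] with the ring-fusion configuration of 21 | C(CC1=C(C)CC[C@@H]2OC(C)(C)C(=O)C[C@@]12C)C1=C(C)CC[C@@H]2OC(C)(C)C(=O)C[C@@]12C
A3 | alternative 2 | 3,3'-(hexa-1,5-diene-2,5-diyl)bis(3-methylcyclohexan-1-one), both quaternary centres set | C=C(CCC(=C)[C@]1(C)CCCC(=O)C1)[C@]1(C)CCCC(=O)C1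
A4 | alternative 2 | hexa-1,5-diyne | C#CCCC#C
A5 | alternative 2 | 3-methylcyclohex-2-en-1-one | CC1=CC(=O)CCC1
A6 | alternative 3 | C2-symmetric bis(bicyclic enol ether) with C7=C8 and C17=C18 and silyl ethers at C3 and C22 | C(CC1=C(C)CC=C2OC(C)(C)[C@H](O[Si](C)(C)C(C)(C)C)CC[C@@]12C)C1=C(C)CC=C2OC(C)(C)[C@H](O[Si](C)(C)C(C)(C)C)CC[C@@]12C
A7 | alternative 3 | C2-symmetric bis(oxepan-2-one) carrying the acyclic tetrasubstituted C10=C11 and C14=C15 alkenes with allyl termini | C(C\C(=C(/C)CC=C)[C@]1(C)CC[C@@H](O[Si](C)(C)C(C)(C)C)C(C)(C)OC1=O)\C(=C(/C)CC=C)[C@]1(C)CC[C@@H](O[Si](C)(C)C(C)(C)C)C(C)(C)OC1=O
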